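**Retrosynthetic overview**

- The angelate is put on last. The ring enoate comes from the enol triflate of a ten-membered β-keto ester.
- The cyclodecene is made by a C-acylative ring expansion: the ester enolate of a side chain attacks a seven-membered lactone, and the ring oxygen it expels then closes the α-methylene-γ-butyrolactone.
- The seven-membered lactone comes from Baeyer–Villiger ring expansion of a cis-2,4-disubstituted cyclohexanone, with retention at the migrating carbon.
- That ketone comes from desymmetrising SN2' alkylation of 4-methylcyclohexanone with a Morita–Baylis–Hillman bromide, itself built from allyl acrylate and an α-alkoxy aldehyde derived from cyclopentene oxide.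
- Ring order: cyclohexanone (bought) → oxepanone → cyclodecene → butyrolactone (the last two in one flask).

Assumption: allyl (ester) and 4-methoxybenzyl (PMB, ether) are protecting groups; atom locants in the "Why" lines are those of the target skeleton (cyclodeca[b]furan: O1, C2, C3, C3a, C4 … C11, C11a).

**Step 1**
Reactants: 1 cyclopentene oxide
Product: 2 (1R)-cyclopent-2-en-1-ol
Conditions: LDA (1.6 equiv), DBU (5 equiv), (1S,3R,4R)-3-(pyrrolidin-1-ylmethyl)-2-azabicyclo[2.2.1]heptane (5 mol %; the enantiomer that gives the R alcohol is used), THF, 0 °C → rt; H2O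
Reagents that add atoms: none
Why: Chiral-lithium-amide-catalysed enantioselective epoxide-to-allylic-alcohol rearrangement desymmetrises the meso epoxide by removing one of the two enantiotopic β-protons, which sets C4 as R.

**Step 2**
Reactants: 2 (1R)-cyclopent-2-en-1-ol
Product: 3 1-{[(1R)-cyclopent-2-en-1-yloxy]methyl}-4-methoxybenzene
Conditions: NaH, PMBCl, Bu4NI (cat.), DMF, 0 °C → rt
Reagents that add atoms: 4-methoxybenzyl chloride, COc1ccc(CCl)cc1
Why: Williamson etherification; a benzyl-type ether is the γ-substituent for which syn conjugate addition is expected in step 6, and it is removed oxidatively at the end.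

**Step 3**
Reactants: 3 1-{[(1R)-cyclopent-2-en-1-yloxy]methyl}-4-methoxybenzene
Product: 5 methyl (4R)-4-[(4-methoxybenzyl)oxy]-5-oxopentanoate, via methoxy hydroperoxide 4 (not isolated)
Conditions: O3, CH2Cl2/MeOH 5:1, NaHCO3, Sudan III, −78 °C; then Ac2O, Et3N, 0 °C → rt
Reagents that add atoms: ozone, [O-][O+]=O; methanol, CO
Why: Terminus-differentiating ozonolysis (Schreiber type): the allylic ether oxygen steers ozonide cleavage so that the carbonyl oxide, trapped by MeOH and dehydrated to the methyl ester, forms at the remote carbon and the aldehyde forms next to C4, whose configuration is untouched.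

**Step 4**
Reactants: 5 methyl (4R)-4-[(4-methoxybenzyl)oxy]-5-oxopentanoate; 6 allyl acrylate (prop-2-en-1-yl prop-2-enoate)
Product: 7 7-methyl 1-prop-2-en-1-yl (3RS,4R)-3-hydroxy-4-[(4-methoxybenzyl)oxy]-2-methylideneheptanedioate
Conditions: DABCO (0.3 equiv), 6 (3 equiv), 1,4-dioxane/H2O 1:1, 0 °C → rt
Reagents that add atoms: none
Why: Morita–Baylis–Hillman reaction of an activated α-alkoxy aldehyde; the new carbinol centre is inconsequential because it becomes sp2 in step 5.

**Step 5**
Reactants: 7 7-methyl 1-prop-2-en-1-yl (3RS,4R)-3-hydroxy-4-[(4-methoxybenzyl)oxy]-2-methylideneheptanedioate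
Product: 8 7-methyl 1-prop-2-en-1-yl (2Z,4R)-2-(bromomethyl)-4-[(4-methoxybenzyl)oxy]hept-2-enedioate
Conditions: NBS, Me2S, CH2Cl2, 0 °C → rt
Reagents that add atoms: N-bromosuccinimide, O=C1CCC(=O)N1Br
Why: Corey–Kim-type activation of the allylic alcohol followed by SN2' attack of bromide gives the transposed, thermodynamically preferred (Z)-2-(bromomethyl)enoate.

**Step 6**
Reactants: 9 4-methylcyclohexan-1-one; 8 7-methyl 1-prop-2-en-1-yl (2Z,4R)-2-(bromomethyl)-4-[(4-methoxybenzyl)oxy]hept-2-enedioate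
Product: 12 7-methyl 1-prop-2-en-1-yl (3R,4R)-4-[(4-methoxybenzyl)oxy]-2-methylidene-3-[(1R,5S)-5-methyl-2-oxocyclohexyl]heptanedioate, via lithium enolate 10 (not isolated), via C-1' epimer mixture 11 (not isolated)
Conditions: (R,R)-bis(1-phenylethyl)amine, n-BuLi, LiCl, THF, −78 °C; 9 (2 equiv); then 8 (1 equiv), −78 → −45 °C; aq. NH4Cl; then p-TsOH (5 mol %), CH2Cl2, rt
Reagents that add atoms: none
Why: Enantioselective deprotonation with a chiral lithium amide (Simpkins–Koga type) gives the (S)-enolate and so sets C10; SN2' allylic alkylation (conjugate addition, bromide loss) then sets C3a, because 1,3-allylic strain holds the C4–H in the alkene plane and the enolate is expected to attack anti to the C5 chain, on the face of the ether oxygen; acid-catalysed enolisation finally places the C11a substituent equatorial, cis to the methyl group.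

**Step 7**
Reactants: 12 7-methyl 1-prop-2-en-1-yl (3R,4R)-4-[(4-methoxybenzyl)oxy]-2-methylidene-3-[(1R,5S)-5-methyl-2-oxocyclohexyl]heptanedioate
Product: 13 (3R,4R)-7-methoxy-4-[(4-methoxybenzyl)oxy]-2-methylidene-3-[(1R,5S)-5-methyl-2-oxocyclohexyl]-7-oxoheptanoic acid
Conditions: Pd(PPh3)4 (3 mol %), morpholine (3 equiv), THF, rt; dil. HCl
Reagents that add atoms: none
Why: Pd(0) π-allyl deallylation (Tsuji–Trost) frees the acrylic acid selectively, before the peracid step so that the allyl alkene is not exposed to it.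

**Step 8**
Reactants: 13 (3R,4R)-7-methoxy-4-[(4-methoxybenzyl)oxy]-2-methylidene-3-[(1R,5S)-5-methyl-2-oxocyclohexyl]-7-oxoheptanoic acid
Product: 14 (3R,4R)-7-methoxy-4-[(4-methoxybenzyl)oxy]-2-methylidene-3-[(2R,4S)-4-methyl-7-oxooxepan-2-yl]-7-oxoheptanoic acid
Conditions: mCPBA (1.5 equiv), CH2Cl2, 0 °C → rt
Reagents that add atoms: 3-chloroperoxybenzoic acid, OOC(=O)c1cccc(Cl)c1
Why: Baeyer–Villiger ring expansion (1,2-shift from carbon to oxygen): the more substituted α-carbon migrates with retention, which creates the O1–C11a bond with the R configuration, while the electron-poor acrylic acid is inert to the peracid.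

**Step 9**
Reactants: 14 (3R,4R)-7-methoxy-4-[(4-methoxybenzyl)oxy]-2-methylidene-3-[(2R,4S)-4-methyl-7-oxooxepan-2-yl]-7-oxoheptanoic acid
Product: 17 methyl (3aR,4R,6Z,10S,11aR)-4-[(4-methoxybenzyl)oxy]-10-methyl-3-methylidene-2-oxo-7-{[(trifluoromethyl)sulfonyl]oxy}-2,3,3a,4,5,8,9,10,11,11a-decahydrocyclodeca[b]furan-6-carboxylate, via ring-expanded keto ester 15 (not isolated), via enol triflate hydroxy acid 16 (not isolated)
Conditions: LiHMDS (2.2 equiv), THF (3 mM, slow addition of 14), −78 → 0 °C; PhNTf2 (1.3 equiv), 0 °C → rt; aq. HCl (pH 3); PPTS (cat.), CH2Cl2, rt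
Reagents that add atoms: N-phenylbis(trifluoromethanesulfonimide), O=S(=O)(N(c1ccccc1)S(=O)(=O)C(F)(F)F)C(F)(F)F
Why: Proposed new method: a C-acylative three-atom ring expansion in which, with the acrylic acid held as its lithium carboxylate (so it is neither a Michael acceptor nor a Dieckmann partner), the C6 ester enolate (in proton-transfer equilibrium with the unproductive lactone enolate through HN(SiMe3)2) adds to the strained ε-lactone carbonyl C7 through a seven-membered transition state, the bicyclic tetrahedral intermediate collapses with loss of O1 to the ten-membered β-keto ester, and proton transfer from that β-keto ester to the C11a alkoxide makes the step irreversible; the chelated lithium enolate is then O-triflated to the Z enol triflate (ring carbons cis) and acid closes the trans γ-lactone from the C11a hydroxyl and the acid without touching a stereocentre; the closest known reactions are the Dieckmann condensation and acyl-transfer ring expansions of lactones by tethered nucleophiles (SmI2 nucleophilic acyl substitution of halo-lactones, Zip-type and successive ring expansions).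

**Step 10**
Reactants: 17 methyl (3aR,4R,6Z,10S,11aR)-4-[(4-methoxybenzyl)oxy]-10-methyl-3-methylidene-2-oxo-7-{[(trifluoromethyl)sulfonyl]oxy}-2,3,3a,4,5,8,9,10,11,11a-decahydrocyclodeca[b]furan-6-carboxylate
Product: 18 methyl (3aR,4R,6E,10S,11aR)-4-[(4-methoxybenzyl)oxy]-10-methyl-3-methylidene-2-oxo-2,3,3a,4,5,8,9,10,11,11a-decahydrocyclodeca[b]furan-6-carboxylate
Conditions: Pd(OAc)2 (5 mol %), PPh3 (10 mol %), HCO2H (2 equiv), n-Bu3N (3 equiv), DMF, 60 °C
Reagents that add atoms: none
Why: Pd-catalysed formate reduction of an enol triflate (Cacchi conditions) replaces OTf by H with retention of alkene geometry, so H-7 ends cis to the ester as in the target.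

**Step 11**
Reactants: 18 methyl (3aR,4R,6E,10S,11aR)-4-[(4-methoxybenzyl)oxy]-10-methyl-3-methylidene-2-oxo-2,3,3a,4,5,8,9,10,11,11a-decahydrocyclodeca[b]furan-6-carboxylate
Product: 19 methyl (3aR,4R,6E,10S,11aR)-4-hydroxy-10-methyl-3-methylidene-2-oxo-2,3,3a,4,5,8,9,10,11,11a-decahydrocyclodeca[b]furan-6-carboxylate
Conditions: DDQ (1.5 equiv), CH2Cl2/pH 7 buffer 10:1, 0 °C → rt
Reagents that add atoms: none
Why: Oxidative PMB ether cleavage under neutral conditions spares the α-methylene lactone and the enoate and avoids base-induced lactonisation of the C4 hydroxyl onto the C6 ester.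

**Step 12**
Reactants: 19 methyl (3aR,4R,6E,10S,11aR)-4-hydroxy-10-methyl-3-methylidene-2-oxo-2,3,3a,4,5,8,9,10,11,11a-decahydrocyclodeca[b]furan-6-carboxylate; 20 angelic acid ((2Z)-2-methylbut-2-enoic acid)
Product: 22 methyl (3aS,4R,6E,10S,11aR)-10-methyl-3-methylidene-4-{[(2Z)-2-methylbut-2-enoyl]oxy}-2-oxo-2,3,3a,4,5,8,9,10,11,11a-decahydrocyclodeca[b]furan-6-carboxylate (CNP0510087.1), via mixed anhydride 21 (not isolated)
Conditions: 20, 2,4,6-trichlorobenzoyl chloride, Et3N, toluene, rt; then 19, toluene, 80 °C (no DMAP)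
Reagents that add atoms: none
Why: Yamaguchi-type esterification through the mixed anhydride, run without nucleophilic catalyst, transfers the angeloyl group without Z → E isomerisation to the tiglate and leaves C4 unchanged.

**Compound list**

1 | cyclopentene oxide (6-oxabicyclo[3.1.0]hexane) | C1CC2OC2C1 | starting material
2 | (1R)-cyclopent-2-en-1-ol | O[C@H]1C=CCC1 | intermediate
3 | 1-{[(1R)-cyclopent-2-en-1-yloxy]methyl}-4-methoxybenzene | COc1ccc(CO[C@H]2C=CCC2)cc1 | intermediate
4 | (2R)-5-hydroperoxy-5-methoxy-2-[(4-methoxybenzyl)oxy]pentanal (epimers at C5, not isolated) | O=C[C@@H](CCC(OC)OO)OCc1ccc(OC)cc1 | intermediate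
5 | methyl (4R)-4-[(4-methoxybenzyl)oxy]-5-oxopentanoate | O=C[C@@H](CCC(=O)OC)OCc1ccc(OC)cc1 | intermediate
6 | allyl acrylate (prop-2-en-1-yl prop-2-enoate) | C=CC(=O)OCC=C | starting material
7 | 7-methyl 1-prop-2-en-1-yl (3RS,4R)-3-hydroxy-4-[(4-methoxybenzyl)oxy]-2-methylideneheptanedioate | C=C(C(=O)OCC=C)C(O)[C@@H](CCC(=O)OC)OCc1ccc(OC)cc1 | intermediate
8 | 7-methyl 1-prop-2-en-1-yl (2Z,4R)-2-(bromomethyl)-4-[(4-methoxybenzyl)oxy]hept-2-enedioate | BrC/C(C(=O)OCC=C)=C\[C@@H](CCC(=O)OC)OCc1ccc(OC)cc1 | intermediate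
9 | 4-methylcyclohexan-1-one | CC1CCC(=O)CC1 | starting material
10 | lithium (4S)-4-methylcyclohex-1-en-1-olate (not isolated) | [Li+].[O-]C1=CC[C@@H](C)CC1 | intermediate
11 | 7-methyl 1-prop-2-en-1-yl (3R,4R)-4-[(4-methoxybenzyl)oxy]-2-methylidene-3-[(1RS,5S)-5-methyl-2-oxocyclohexyl]heptanedioate (not isolated) | C=CCOC(=O)C(=C)[C@@H](C1C[C@@H](C)CCC1=O)[C@@H](CCC(=O)OC)OCc1ccc(OC)cc1 | intermediate
12 | 7-methyl 1-prop-2-en-1-yl (3R,4R)-4-[(4-methoxybenzyl)oxy]-2-methylidene-3-[(1R,5S)-5-methyl-2-oxocyclohexyl]heptanedioate | C=CCOC(=O)C(=C)[C@@H]([C@H]1C[C@@H](C)CCC1=O)[C@@H](CCC(=O)OC)OCc1ccc(OC)cc1 | intermediate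
13 | (3R,4R)-7-methoxy-4-[(4-methoxybenzyl)oxy]-2-methylidene-3-[(1R,5S)-5-methyl-2-oxocyclohexyl]-7-oxoheptanoic acid | OC(=O)C(=C)[C@@H]([C@H]1C[C@@H](C)CCC1=O)[C@@H](CCC(=O)OC)OCc1ccc(OC)cc1 | intermediate
14 | (3R,4R)-7-methoxy-4-[(4-methoxybenzyl)oxy]-2-methylidene-3-[(2R,4S)-4-methyl-7-oxooxepan-2-yl]-7-oxoheptanoic acid | OC(=O)C(=C)[C@@H]([C@H]1C[C@@H](C)CCC(=O)O1)[C@@H](CCC(=O)OC)OCc1ccc(OC)cc1 | intermediate
15 | 2-[(1S,2R,4S,10R)-2-hydroxy-8-(methoxycarbonyl)-10-[(4-methoxybenzyl)oxy]-4-methyl-7-oxocyclodecyl]prop-2-enoic acid (present as its dilithium carboxylate/enolate, not isolated) | OC(=O)C(=C)[C@H]1[C@H](O)C[C@@H](C)CCC(=O)C(C(=O)OC)C[C@H]1OCc1ccc(OC)cc1 | intermediate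
16 | 2-[(1S,2R,4S,7Z,10R)-2-hydroxy-8-(methoxycarbonyl)-10-[(4-methoxybenzyl)oxy]-4-methyl-7-{[(trifluoromethyl)sulfonyl]oxy}cyclodec-7-en-1-yl]prop-2-enoic acid (not isolated) | OC(=O)C(=C)[C@H]1[C@H](O)C[C@@H](C)CC/C(OS(=O)(=O)C(F)(F)F)=C(/C(=O)OC)C[C@H]1OCc1ccc(OC)cc1 | intermediate
17 | methyl (3aR,4R,6Z,10S,11aR)-4-[(4-methoxybenzyl)oxy]-10-methyl-3-methylidene-2-oxo-7-{[(trifluoromethyl)sulfonyl]oxy}-2,3,3a,4,5,8,9,10,11,11a-decahydrocyclodeca[b]furan-6-carboxylate | C=C1C(=O)O[C@@H]2C[C@@H](C)CC/C(OS(=O)(=O)C(F)(F)F)=C(/C(=O)OC)C[C@@H](OCc3ccc(OC)cc3)[C@@H]12 | intermediate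
18 | methyl (3aR,4R,6E,10S,11aR)-4-[(4-methoxybenzyl)oxy]-10-methyl-3-methylidene-2-oxo-2,3,3a,4,5,8,9,10,11,11a-decahydrocyclodeca[b]furan-6-carboxylate | C=C1C(=O)O[C@@H]2C[C@@H](C)CC/C=C(/C(=O)OC)C[C@@H](OCc3ccc(OC)cc3)[C@@H]12 | intermediate
19 | methyl (3aR,4R,6E,10S,11aR)-4-hydroxy-10-methyl-3-methylidene-2-oxo-2,3,3a,4,5,8,9,10,11,11a-decahydrocyclodeca[b]furan-6-carboxylate | C=C1C(=O)O[C@@H]2C[C@@H](C)CC/C=C(/C(=O)OC)C[C@@H](O)[C@@H]12 | intermediate
20 | angelic acid ((2Z)-2-methylbut-2-enoic acid) | C/C=C(/C)C(=O)O | starting material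
21 | (2Z)-2-methylbut-2-enoic 2,4,6-trichlorobenzoic anhydride (not isolated) | C/C=C(/C)C(=O)OC(=O)c1c(Cl)cc(Cl)cc1Cl | intermediate
22 | methyl (3aS,4R,6E,10S,11aR)-10-methyl-3-methylidene-4-{[(2Z)-2-methylbut-2-enoyl]oxy}-2-oxo-2,3,3a,4,5,8,9,10,11,11a-decahydrocyclodeca[b]furan-6-carboxylate | C=C1C(=O)O[C@@H]2C[C@@H](C)CC/C=C(/C(=O)OC)C[C@@H](OC(=O)/C(C)=C\C)[C@@H]12 | target

**Step count and risk**

Total steps: 12. Longest linear sequence: 12 (1 → 22); compounds 6, 9 and 20 enter directly.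

Three steps most likely to fail:

Step 9 (the proposed new ring expansion). The enolate may be consumed intermolecularly, or the lactone enolate may dominate and nothing productive happen. The fallback sets out from 14 and comes back at 17. The strained seven-membered lactone of 14 is hydrolysed selectively (LiOH, 1.0 equiv, THF/H2O, 0 °C) and acidified, whereupon the C11a hydroxyl closes the γ-lactone to give (4S)-5-[(2R,3R)-3-{(1R)-4-methoxy-1-[(4-methoxybenzyl)oxy]-4-oxobutyl}-4-methylidene-5-oxooxolan-2-yl]-4-methylpentanoic acid F1. Oxalyl chloride with catalytic DMF converts it into the corresponding pentanoyl chloride F2. A titanium-mediated crossed Claisen macrocyclisation (TiCl4, Bu3N, N-methylimidazole, CH2Cl2, −45 °C, syringe-pump addition), in which only the acid chloride can act as the electrophile, gives methyl (3aR,4R,6RS,10S,11aR)-4-[(4-methoxybenzyl)oxy]-10-methyl-3-methylidene-2,7-dioxododecahydrocyclodeca[b]furan-6-carboxylate F3. NaH followed by PhNTf2 then gives 17.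

Step 6 (enantiotopic-group selection and C3a facial selectivity in one alkylation). The ee or the C3a ratio may be poor.

Step 10 (vinyl–palladium chemistry next to an α-methylene lactone: Heck-type closure, conjugate reduction or exo-to-endo isomerisation are possible). The fallback sets out from 14 and comes back at 18 without any palladium hydride. Step 9 is run with an acidic quench in place of the triflimide, followed by PPTS, to give the keto ester F3 (the compound described in the fallback to step 9). NaBH4/CeCl3 (MeOH, −78 °C) reduces it to methyl (3aR,4R,10S,11aR)-7-hydroxy-4-[(4-methoxybenzyl)oxy]-10-methyl-3-methylidene-2-oxododecahydrocyclodeca[b]furan-6-carboxylate F4. MsCl/Et3N gives the 7-[(methanesulfonyl)oxy] analogue F5, and DBU effects E1cB elimination to the thermodynamically preferred enoate 18.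

**Further compounds**

F1 | step 9 | (4S)-5-[(2R,3R)-3-{(1R)-4-methoxy-1-[(4-methoxybenzyl)oxy]-4-oxobutyl}-4-methylidene-5-oxooxolan-2-yl]-4-methylpentanoic acid | C=C1C(=O)O[C@H](C[C@@H](C)CCC(=O)O)[C@H]1[C@@H](CCC(=O)OC)OCc1ccc(OC)cc1
F2 | step 9 | (4S)-5-[(2R,3R)-3-{(1R)-4-methoxy-1-[(4-methoxybenzyl)oxy]-4-oxobutyl}-4-methylidene-5-oxooxolan-2-yl]-4-methylpentanoyl chloride | C=C1C(=O)O[C@H](C[C@@H](C)CCC(=O)Cl)[C@H]1[C@@H](CCC(=O)OC)OCc1ccc(OC)cc1
F3 | step 9 | methyl (3aR,4R,6RS,10S,11aR)-4-[(4-methoxybenzyl)oxy]-10-methyl-3-methylidene-2,7-dioxododecahydrocyclodeca[b]furan-6-carboxylate | C=C1C(=O)O[C@@H]2C[C@@H](C)CCC(=O)C(C(=O)OC)C[C@@H](OCc3ccc(OC)cc3)[C@@H]12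
F4 | step 10 | methyl (3aR,4R,10S,11aR)-7-hydroxy-4-[(4-methoxybenzyl)oxy]-10-methyl-3-methylidene-2-oxododecahydrocyclodeca[b]furan-6-carboxylate (C6/C7 epimers) | C=C1C(=O)O[C@@H]2C[C@@H](C)CCC(O)C(C(=O)OC)C[C@@H](OCc3ccc(OC)cc3)[C@@H]12
F5 | step 10 | methyl (3aR,4R,10S,11aR)-7-[(methanesulfonyl)oxy]-4-[(4-methoxybenzyl)oxy]-10-methyl-3-methylidene-2-oxododecahydrocyclodeca[b]furan-6-carboxylate (C6/C7 epimers) | C=C1C(=O)O[C@@H]2C[C@@H](C)CCC(OS(C)(=O)=O)C(C(=O)OC)C[C@@H](OCc3ccc(OC)cc3)[C@@H]12
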